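**Retrosynthetic overview**
- The target is released from its tris-TBS ether by fluoride. No ring is formed in the route: guaiacyl ring A and syringyl ring B are bought as dihydroconiferyl alcohol and syringic acid.
- Key disconnection: the C(=O)–CH(OAr) bond, made by a nickel-catalysed enantioconvergent decarboxylative acylation of a racemic N-acyloxyphthalimide (2-aryloxy-3-silyloxypropanoate) with silyl-protected syringoyl chloride. This one step joins the halves, installs the ketone, expels the CO2 activating group and sets the only stereocentre from a racemate.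
- Enabling feature: the methine carbon carries the ether oxygen of ring A, whose lone pair stabilises a planar radical at that carbon, so a carboxyl group placed there is a traceless, configuration-erasing handle. Its neighbour is an aroyl carbon on ring B, available as an acid chloride.
- Racemic acid half: Mitsunobu etherification of mono-silylated dihydroconiferyl alcohol with racemic O-silyl methyl glycerate, then saponification and esterification with N-hydroxyphthalimide.
- Acyl half: bis-silylation of syringic acid, then oxalyl chloride/DMF on the silyl ester.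

Key step: step 8

Assumption: methyl (±)-glycerate is taken as a catalogue compound, and the sense of induction of (S,S)-Ph-BOX in step 8 is assumed; the antipodal ligand is used if the first run shows the opposite sense. TBS = tert-butyldimethylsilyl.

Step 1
Reactants: 1 dihydroconiferyl alcohol [4-(3-hydroxypropyl)-2-methoxyphenol]
Product: 2 4-[3-(TBS-oxy)propyl]-2-methoxyphenol
Conditions: TBSCl (1.05 equiv), imidazole (2 equiv), CH2Cl2, 0 °C
Reagents that add atoms: tert-butyldimethylsilyl chloride, CC(C)(C)[Si](C)(C)Cl
Why: Chemoselective silyl ether formation, in which the unhindered primary alcohol should react with the N-silylimidazolium faster than the hydrogen-bonded, ortho-methoxy-flanked phenol when one equivalent is used cold; any bis-silylated material can be returned to 2 with K2CO3/MeOH.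

Step 2
Reactants: 3 methyl (±)-2,3-dihydroxypropanoate (methyl glycerate)
Product: 4 methyl (±)-3-(TBS-oxy)-2-hydroxypropanoate
Conditions: TBSCl (1.05 equiv), imidazole (1.5 equiv), CH2Cl2, 0 °C to rt
Reagents that add atoms: tert-butyldimethylsilyl chloride, CC(C)(C)[Si](C)(C)Cl
Why: Selective silylation of the primary hydroxyl over the more hindered, ester-deactivated secondary hydroxyl (silyl ether protection).

Step 3
Reactants: 2 4-[3-(TBS-oxy)propyl]-2-methoxyphenol; 4 methyl (±)-3-(TBS-oxy)-2-hydroxypropanoate
Product: 5 methyl (±)-3-(TBS-oxy)-2-{4-[3-(TBS-oxy)propyl]-2-methoxyphenoxy}propanoate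
Conditions: PPh3 (1.3 equiv), DIAD (1.3 equiv), THF, 0 °C to rt
Reagents that add atoms: none
Why: Mitsunobu etherification, in which the phenol (pKa about 10) displaces the oxyphosphonium of the α-hydroxy ester by SN2 at a carbon activated by the ester; the centre is racemic, so the inversion has no consequence.

Step 4
Reactants: 5 methyl (±)-3-(TBS-oxy)-2-{4-[3-(TBS-oxy)propyl]-2-methoxyphenoxy}propanoate
Product: 6 (±)-3-(TBS-oxy)-2-{4-[3-(TBS-oxy)propyl]-2-methoxyphenoxy}propanoic acid
Conditions: LiOH·H2O (2 equiv), THF/H2O 3:1, 0 °C; then 1 M HCl to pH 4, 0 °C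
Reagents that add atoms: lithium hydroxide, [Li+].[OH-]
Why: Ester saponification, which primary alkyl TBS ethers tolerate and in which silyloxide is too poor a leaving group for E1cB loss; enolisation is harmless at a racemic centre.

Step 5
Reactants: 6 (±)-3-(TBS-oxy)-2-{4-[3-(TBS-oxy)propyl]-2-methoxyphenoxy}propanoic acid
Product: 7 1,3-dioxoisoindolin-2-yl (±)-3-(TBS-oxy)-2-{4-[3-(TBS-oxy)propyl]-2-methoxyphenoxy}propanoate (racemic N-acyloxyphthalimide)
Conditions: N-hydroxyphthalimide (1.1 equiv), DIC (1.1 equiv), DMAP (5 mol %), CH2Cl2, 0 °C to rt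
Reagents that add atoms: N-hydroxyphthalimide, O=C1c2ccccc2C(=O)N1O
Why: Carbodiimide (Steglich-type) esterification gives the redox-active ester under nearly neutral conditions, so the base-sensitive α-aryloxy-β-silyloxy ester is not exposed to elimination.

Step 6
Reactants: 8 syringic acid (4-hydroxy-3,5-dimethoxybenzoic acid)
Product: 9 tert-butyldimethylsilyl 4-(TBS-oxy)-3,5-dimethoxybenzoate
Conditions: TBSCl (2.4 equiv), imidazole (5 equiv), DMF, rt to 40 °C
Reagents that add atoms: tert-butyldimethylsilyl chloride, CC(C)(C)[Si](C)(C)Cl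
Why: Exhaustive silylation converts the phenol into its silyl ether and the acid into its silyl ester in one operation (silyl ether and silyl ester formation).

Step 7
Reactants: 9 tert-butyldimethylsilyl 4-(TBS-oxy)-3,5-dimethoxybenzoate
Product: 10 4-(TBS-oxy)-3,5-dimethoxybenzoyl chloride
Conditions: (COCl)2 (1.2 equiv), DMF (cat.), CH2Cl2, 0 °C to rt; evaporate, use crude
Reagents that add atoms: oxalyl chloride, O=C(Cl)C(=O)Cl
Why: Vilsmeier-mediated conversion of a silyl ester into the acid chloride under neutral, HCl-free conditions, which should leave the aryl silyl ether intact (acid chloride formation from a silyl ester).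

Step 8
Reactants: 7 racemic N-acyloxyphthalimide (1.0 equiv); 10 4-(TBS-oxy)-3,5-dimethoxybenzoyl chloride (1.5 equiv)
Product: 12 (R)-3-(TBS-oxy)-1-[4-(TBS-oxy)-3,5-dimethoxyphenyl]-2-{4-[3-(TBS-oxy)propyl]-2-methoxyphenoxy}propan-1-one, via α-aryloxyalkyl radical 11 (not isolated)
Conditions: NiBr2·DME (10 mol %), (S,S)-Ph-BOX [2,2'-(propane-2,2-diyl)bis((4S)-4-phenyl-4,5-dihydrooxazole)] (12 mol %), Mn powder (3 equiv), 3 Å MS, DMA/THF 3:7, 10 °C
Reagents that add atoms: none
Why: Proposed new method: zerovalent nickel carrying the chiral bis(oxazoline) inserts into the C–Cl bond of 10 to give a divalent aroylnickel chloride, while single-electron reduction of the N-acyloxyphthalimide of either enantiomer of 7 (by monovalent nickel or by Mn) expels phthalimide anion and CO2 and leaves the same planar, oxygen-stabilised radical 11, so the racemic centre is erased before the new bond forms. Radical 11 is captured by the aroylnickel complex to give a trivalent acyl(alkyl)nickel species that reductively eliminates the C(=O)–CH(OAr) bond, and Mn returns the resulting monovalent nickel to the zerovalent state. The closest known reactions are the nickel/bis(oxazoline)-catalysed enantioconvergent reductive acyl coupling of racemic secondary benzylic chlorides with acid chlorides (Mn as reductant) and the nickel-catalysed ketone synthesis from N-acyloxyphthalimides and acyl electrophiles; the new element is an α-aryloxyalkyl radical in the enantioselective manifold. No ring is closed; the only stereocentre is set by the ligand, since radical capture at nickel is reversible and the diastereomeric trivalent nickel intermediates are sorted by their rates of reductive elimination inside the C2-symmetric bis(oxazoline) pocket, possibly helped by transient coordination of the ether oxygen on the radical carbon. Cross-coupling over homocoupling is needed and is secured by the different activation modes of the partners (two-electron oxidative addition for the acyl chloride, one-electron reduction for the redox-active ester), and the radical forms only at the carbon that carries the carboxyl activating group. Product 12 should keep its configuration because the medium contains no amine base and an α-aryloxy ketone is less C–H acidic than the α-aryl ketones that survive this reaction type.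

Step 9
Reactants: 12 (R)-tris-TBS ketone
Product: 13 (R)-3-hydroxy-1-(4-hydroxy-3,5-dimethoxyphenyl)-2-[4-(3-hydroxypropyl)-2-methoxyphenoxy]propan-1-one (target)
Conditions: HF·pyridine, pyridine, THF, 0 °C to rt; pH 7 phosphate buffer work-up
Reagents that add atoms: none
Why: Fluoride-mediated silyl ether cleavage under buffered, mildly acidic conditions should remove the aryl and both primary alkyl TBS groups without the basic medium that would enolise the α-carbon or trigger retro-aldol loss of formaldehyde from the β-hydroxy ketone.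

**Compound list**
1 | dihydroconiferyl alcohol, 4-(3-hydroxypropyl)-2-methoxyphenol | COc1cc(CCCO)ccc1O | starting material
2 | 4-[3-(tert-butyldimethylsilyloxy)propyl]-2-methoxyphenol | COc1cc(CCCO[Si](C)(C)C(C)(C)C)ccc1O | intermediate
3 | methyl (±)-2,3-dihydroxypropanoate | COC(=O)C(O)CO | starting material
4 | methyl (±)-3-(tert-butyldimethylsilyloxy)-2-hydroxypropanoate | COC(=O)C(O)CO[Si](C)(C)C(C)(C)C | intermediate
5 | methyl (±)-3-(tert-butyldimethylsilyloxy)-2-{4-[3-(tert-butyldimethylsilyloxy)propyl]-2-methoxyphenoxy}propanoate | COC(=O)C(CO[Si](C)(C)C(C)(C)C)Oc1ccc(CCCO[Si](C)(C)C(C)(C)C)cc1OC | intermediate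
6 | (±)-3-(tert-butyldimethylsilyloxy)-2-{4-[3-(tert-butyldimethylsilyloxy)propyl]-2-methoxyphenoxy}propanoic acid | OC(=O)C(CO[Si](C)(C)C(C)(C)C)Oc1ccc(CCCO[Si](C)(C)C(C)(C)C)cc1OC | intermediate
7 | 1,3-dioxoisoindolin-2-yl (±)-3-(tert-butyldimethylsilyloxy)-2-{4-[3-(tert-butyldimethylsilyloxy)propyl]-2-methoxyphenoxy}propanoate | O=C(ON1C(=O)c2ccccc2C1=O)C(CO[Si](C)(C)C(C)(C)C)Oc1ccc(CCCO[Si](C)(C)C(C)(C)C)cc1OC | intermediate
8 | syringic acid, 4-hydroxy-3,5-dimethoxybenzoic acid | COc1cc(C(=O)O)cc(OC)c1O | starting material
9 | tert-butyldimethylsilyl 4-(tert-butyldimethylsilyloxy)-3,5-dimethoxybenzoate | COc1cc(C(=O)O[Si](C)(C)C(C)(C)C)cc(OC)c1O[Si](C)(C)C(C)(C)C | intermediate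
10 | 4-(tert-butyldimethylsilyloxy)-3,5-dimethoxybenzoyl chloride | COc1cc(C(=O)Cl)cc(OC)c1O[Si](C)(C)C(C)(C)C | intermediate
11 | 2-(tert-butyldimethylsilyloxy)-1-{4-[3-(tert-butyldimethylsilyloxy)propyl]-2-methoxyphenoxy}ethyl radical (not isolated) | COc1cc(CCCO[Si](C)(C)C(C)(C)C)ccc1O[CH]CO[Si](C)(C)C(C)(C)C | intermediate
12 | (R)-3-(tert-butyldimethylsilyloxy)-1-[4-(tert-butyldimethylsilyloxy)-3,5-dimethoxyphenyl]-2-{4-[3-(tert-butyldimethylsilyloxy)propyl]-2-methoxyphenoxy}propan-1-one | COc1cc(CCCO[Si](C)(C)C(C)(C)C)ccc1O[C@H](CO[Si](C)(C)C(C)(C)C)C(=O)c1cc(OC)c(O[Si](C)(C)C(C)(C)C)c(OC)c1 | intermediate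
13 | (R)-3-hydroxy-1-(4-hydroxy-3,5-dimethoxyphenyl)-2-[4-(3-hydroxypropyl)-2-methoxyphenoxy]propan-1-one | COc1cc(CCCO)ccc1O[C@H](CO)C(=O)c1cc(OC)c(O)c(OC)c1 | target

**Step count and risks**
Total steps: 9. Longest linear sequence: 6 (steps 1, 3, 4, 5, 8, 9).

Steps most likely to fail:

1. Step 8. The bis(oxazoline)–nickel complex may discriminate poorly between the faces of a non-benzylic α-aryloxyalkyl radical, or radical dimerisation and acyl homocoupling may outrun cross-coupling. The fallback uses known chemistry, sets out from phenol 2 and returns at 12, making the same bond with the configuration drawn from the chiral pool. Commercial methyl (S)-2,3-dihydroxypropanoate is silylated (TBSCl, imidazole) to methyl (S)-3-(tert-butyldimethylsilyloxy)-2-hydroxypropanoate F1. Mitsunobu etherification with 2 (PPh3, DIAD, THF) proceeds with inversion to methyl (R)-3-(tert-butyldimethylsilyloxy)-2-{4-[3-(tert-butyldimethylsilyloxy)propyl]-2-methoxyphenoxy}propanoate F2. Aminolysis with MeNH(OMe)·HCl/iPrMgCl (THF, −20 °C) gives (R)-3-(tert-butyldimethylsilyloxy)-2-{4-[3-(tert-butyldimethylsilyloxy)propyl]-2-methoxyphenoxy}-N-methoxy-N-methylpropanamide F3. Separately, commercial 4-bromo-2,6-dimethoxyphenol is silylated to (4-bromo-2,6-dimethoxyphenoxy)(tert-butyl)dimethylsilane F4. Bromine–lithium exchange (n-BuLi, THF, −78 °C) gives [4-(tert-butyldimethylsilyloxy)-3,5-dimethoxyphenyl]lithium F5, which adds to F3 at −78 °C (Weinreb ketone synthesis, NH4Cl quench) to deliver 12.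

2. Step 9. Once the free β-hydroxy ketone is exposed to fluoride, the enolisable α-carbon may lose configuration, or retro-aldol loss of formaldehyde or dehydration may occur. The fallback sets out from 12 and returns at 13, unveiling the ketone last under neutral oxidation. NaBH4/CeCl3·7H2O (MeOH/THF, −40 °C) reduces 12 to (1RS,2R)-3-(tert-butyldimethylsilyloxy)-1-[4-(tert-butyldimethylsilyloxy)-3,5-dimethoxyphenyl]-2-{4-[3-(tert-butyldimethylsilyloxy)propyl]-2-methoxyphenoxy}propan-1-ol F6, in which the aryloxy-bearing carbon is no longer enolisable. TBAF (THF, rt) gives (1RS,2R)-1-(4-hydroxy-3,5-dimethoxyphenyl)-2-[4-(3-hydroxypropyl)-2-methoxyphenoxy]propane-1,3-diol F7. DDQ (1.1 equiv, dioxane, rt), which dehydrogenates para-hydroxybenzylic alcohols selectively and leaves primary aliphatic alcohols alone, then gives 13.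

3. Step 3. The activated α-hydroxy ester may eliminate, the silyl group may migrate, or SN2 displacement at the hindered secondary carbon may be slow. The fallback sets out from 2 and returns at 5, building the hydroxymethyl carbon by aldol chemistry instead of forming the ether at a secondary carbon. O-Alkylation of 2 with methyl bromoacetate (K2CO3, acetone, reflux) gives methyl 2-{4-[3-(tert-butyldimethylsilyloxy)propyl]-2-methoxyphenoxy}acetate F8. Enolisation with LiN(iPr)2 (THF, −78 °C) and trapping with monomeric formaldehyde gives methyl (±)-3-hydroxy-2-{4-[3-(tert-butyldimethylsilyloxy)propyl]-2-methoxyphenoxy}propanoate F9, which is silylated (TBSCl, imidazole) to 5.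

Further compounds
F1 | step 8 | methyl (S)-3-(tert-butyldimethylsilyloxy)-2-hydroxypropanoate | COC(=O)[C@@H](O)CO[Si](C)(C)C(C)(C)C
F2 | step 8 | methyl (R)-3-(tert-butyldimethylsilyloxy)-2-{4-[3-(tert-butyldimethylsilyloxy)propyl]-2-methoxyphenoxy}propanoate | COc1cc(CCCO[Si](C)(C)C(C)(C)C)ccc1O[C@H](CO[Si](C)(C)C(C)(C)C)C(=O)OC
F3 | step 8 | (R)-3-(tert-butyldimethylsilyloxy)-2-{4-[3-(tert-butyldimethylsilyloxy)propyl]-2-methoxyphenoxy}-N-methoxy-N-methylpropanamide | COc1cc(CCCO[Si](C)(C)C(C)(C)C)ccc1O[C@H](CO[Si](C)(C)C(C)(C)C)C(=O)N(C)OC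
F4 | step 8 | (4-bromo-2,6-dimethoxyphenoxy)(tert-butyl)dimethylsilane | COc1cc(Br)cc(OC)c1O[Si](C)(C)C(C)(C)C
F5 | step 8 | [4-(tert-butyldimethylsilyloxy)-3,5-dimethoxyphenyl]lithium | [Li]c1cc(OC)c(O[Si](C)(C)C(C)(C)C)c(OC)c1
F6 | step 9 | (1RS,2R)-3-(tert-butyldimethylsilyloxy)-1-[4-(tert-butyldimethylsilyloxy)-3,5-dimethoxyphenyl]-2-{4-[3-(tert-butyldimethylsilyloxy)propyl]-2-methoxyphenoxy}propan-1-ol | COc1cc(CCCO[Si](C)(C)C(C)(C)C)ccc1O[C@H](CO[Si](C)(C)C(C)(C)C)C(O)c1cc(OC)c(O[Si](C)(C)C(C)(C)C)c(OC)c1
F7 | step 9 | (1RS,2R)-1-(4-hydroxy-3,5-dimethoxyphenyl)-2-[4-(3-hydroxypropyl)-2-methoxyphenoxy]propane-1,3-diol | COc1cc(CCCO)ccc1O[C@H](CO)C(O)c1cc(OC)c(O)c(OC)c1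
F8 | step 3 | methyl 2-{4-[3-(tert-butyldimethylsilyloxy)propyl]-2-methoxyphenoxy}acetate | COC(=O)COc1ccc(CCCO[Si](C)(C)C(C)(C)C)cc1OC
F9 | step 3 | methyl (±)-3-hydroxy-2-{4-[3-(tert-butyldimethylsilyloxy)propyl]-2-methoxyphenoxy}propanoate | COC(=O)C(CO)Oc1ccc(CCCO[Si](C)(C)C(C)(C)C)cc1OC
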